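| flask | starting material | coupling partner | time |
|---|---|---|---|
| south | 0.600 M | 1.20 M |  |
| north-east | 0.240 M | 0.840 M |  |
| north-west | 1.80 M | 1.20 M |  |
| south-east | 0.600 M | 0.600 M |  |
| south-west | 2.40 M | 4.80 M | 59 min |

| run | time / min | [target] / M |
|---|---|---|
| south run | 3.4 | 0.032 |
| south run | 10 | 0.063 |
| south run | 19 | 0.100 |
| south run | 31 | 0.143 |
| south run | 44 | 0.148 |
| south run | 59 | 0.165 |
| north-east run | 3.4 | 0.015 |
| north-east run | 10 | 0.037 |
| north-east run | 19 | 0.044 |
| north-east run | 31 | 0.060 |
| north-east run | 44 | 0.066 |
| north-east run | 59 | 0.084 |
| north-west run | 3.4 | 0.054 |
| north-west run | 10 | 0.114 |
| north-west run | 19 | 0.185 |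
| north-west run | 31 | 0.243 |
| north-west run | 44 | 0.285 |
| north-west run | 59 | 0.320 |
| south-east run | 3.4 | 0.015 |
| south-east run | 10 | 0.042 |
| south-east run | 19 | 0.060 |
| south-east run | 31 | 0.084 |
| south-east run | 44 | 0.107 |
| south-east run | 59 | 0.129 |

(each reading ± 0.006 M)

- reaction order in [starting material] at the outset, round the charge of the south run, defined at two percent of the starting material turned into target (one fixed amount of target, the same in the runs compared)
- reaction order in [coupling partner] at the outset, round the charge of the south run, defined at two percent of the starting material turned into target
- target in the south-west run at 59 min, as a share of the starting material charged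

- Overall: starting material + coupling partner -> target.
- Constant volume, constant temperature.
- What is held in complexes is read along with the free species.
- "The second partner" is coupling partner.
- An order is taken over about fifteen percent of the charge, up and down.

At early times the south run makes target at about 0.00630 M min⁻¹, read over its first 10 min, yet at 59 min it holds 0.165 M. I therefore read c(target) as a stock drained while it fills, and its lifetime as final stock over early rate, 26.2 min in the south run. I assume that the drain uses coupling partner, and so I take the lifetime as inverse to c(coupling partner). The readings hint at this and prove nothing: the south-east run, with less coupling partner, stands at 0.600 of the south run at 19 min and at a higher 0.782 at 59 min. The number I carry is the holding constant, lifetime times c(coupling partner): 1890 M·s.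

In the south-west run this gives a lifetime of 6.55 min at the charged coupling partner, so 59 min counts 9.01 such lifetimes. The run consumes coupling partner, so the lifetime lengthens as it goes and that count is an upper one. As a rough estimate I still take the stock to be rate times lifetime. The first readings of south against south-east give a partner order of 1.09, which I take as one, so the partner cancels between rate and lifetime. The readings at 10 min of north-west against south give a starting-material order of 0.540. The stock is then 0.349 M, or 14.5% of the charge.

The forecast differs from my share: it gives orders 0.5 and 1 and a share of 18%, on the ground that “Halving the partner halves both the rate and k, leaving the plateau unchanged”.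

The flask gives orders 0.59 and 0.96 and a share of 14.5%.

    starting material + coupling partner ⇌ intermediate, settled at all times (0.3880 L mol⁻¹)
    starting material + coupling partner → target (0.06420 L mol⁻¹ min⁻¹)
    2 starting material ⇌ idle substrate dimer, settled at all times (18.80 L mol⁻¹)
    target + coupling partner → side product (0.02496 L mol⁻¹ min⁻¹)

The drain is over-reaction, target + coupling partner → side product: without it the south-west run holds 81.3% of its charge at 59 min, against 14.5% with it. The south-east run tests the same constant. Its lifetime at the charged coupling partner is 52.4 min, and its early rate of 0.0038 M min⁻¹ gives a stock of 0.199 M. After 91.9 min, which is 1.75 lifetimes, the rise towards that stock gives 0.165 M, where the flask stands at a quarter of its charge, 0.150 M.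

(The earlier runs and the new flask stem from a simulated flask on assumed constants, and the scatter is random.)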